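**Plan**

1. Retrosynthesis: the six O–Si bonds and the exocyclic C=CH2 (methylenation of a deoxybenzoin CH2) are cut first. The C3–C3a bond of the dihydrobenzofuran is then cut by reversing a 1,2-aryl shift, which returns C3a to the aroyl carbon and gives a (2R)-2,4-diaryl-2H-chromene. The chromene is cut at C4–C4a (alkyne hydroarylation), at the aryl O–C2 bond (Mitsunobu) and at the C2–alkyne bond (alkynylation of an aldehyde).
2. Forward: the phloroglucinol ketone and a diaryl propargylic alcohol are joined as an ether, the pyran ring closes (6-endo), the pyran contracts to the dihydrofuran with its C4 pushed out as the aryl ketone carbonyl, then the methylene is added and the silyl groups are removed.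
3. Enabling feature: C3 of the dihydrofuran carries an exocyclic aroyl carbon, so C3 and that carbonyl carbon map onto C3 and C4 of a chromene. C3a of the phloroglucinol ring (ortho to O1 and to the C4 oxygen, para to the C6 oxygen) is an exceptionally good migrating carbon.
4. Stereochemistry: C2 comes from a BINOL–titanium alkynylation (R carbinol) that is inverted in the Mitsunobu etherification. C3 comes from anti addition of the iodane and inversion in the shift, which gives the trans (2R,3R) isomer, also the thermodynamic one.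

Key step: step 7

TBS = tert-butyldimethylsilyl; TBSO = tert-butyldimethylsilyloxy.
Assumption: (S)-BINOL/Ti(OiPr)4 is taken to deliver the (R)-propargylic alcohol, as it does for phenylacetylene and benzaldehyde; if the sense proves opposite, (R)-BINOL is used and nothing else changes.

**Route**

Step 1
Reactants: 1 2,4-dihydroxybenzaldehyde
Product: 2 2,4-bis(TBSO)benzaldehyde
Conditions: TBSCl (2.5 equiv), imidazole, DMF, rt
Reagents that add atoms: tert-butyldimethylsilyl chloride, CC(C)(C)[Si](C)(C)Cl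
Why: Imidazole-promoted silylation of both phenols should go to completion with excess TBSCl in DMF, the chelated ortho hydroxyl reacting last.

Step 2
Reactants: 2 2,4-bis(TBSO)benzaldehyde
Product: 3 1-ethynyl-2,4-bis(TBSO)benzene
Conditions: Me3SiCHN2, n-BuLi, THF, −78 °C; then 2, −78 °C to rt
Reagents that add atoms: trimethylsilyldiazomethane, C[Si](C)(C)C=[N+]=[N-]
Why: Colvin homologation (addition of the lithiated silyldiazomethane, Peterson-type loss of silanolate, loss of N2 and 1,2-hydride shift) should give the terminal alkyne without the carbonate/methanol medium of the Ohira–Bestmann variant, which would cleave aryl silyl ethers.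

Step 3
Reactants: 3 1-ethynyl-2,4-bis(TBSO)benzene (2 equiv, excess recovered); 4 4-(TBSO)benzaldehyde
Product: 5 (1R)-3-[2,4-bis(TBSO)phenyl]-1-[4-(TBSO)phenyl]prop-2-yn-1-ol
Conditions: Et2Zn, toluene, reflux; then (S)-BINOL (20 mol%), Ti(OiPr)4 (50 mol%), CH2Cl2, rt
Reagents that add atoms: none
Why: BINOL–titanium-catalysed enantioselective addition of an alkynylzinc to an aromatic aldehyde, in which the chiral titanium complex exposes one face of the coordinated aldehyde so that the R carbinol should form.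

Step 4
Reactants: 6 2-(4-hydroxyphenyl)-1-(2,4,6-trihydroxyphenyl)ethan-1-one
Product: 7 1-[2-hydroxy-4,6-bis(TBSO)phenyl]-2-[4-(TBSO)phenyl]ethan-1-one
Conditions: TBSCl (3.1 equiv), imidazole, DMF, 0 °C to rt
Reagents that add atoms: tert-butyldimethylsilyl chloride, CC(C)(C)[Si](C)(C)Cl
Why: Silylation should stop after three phenols because the remaining ortho hydroxyl is hydrogen-bonded to the ketone and is the least reactive, which leaves exactly the oxygen needed for the ether.

Step 5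
Reactants: 5 (R)-propargylic alcohol; 7 chelated phenol
Product: 8 1-{2-{[(1S)-3-[2,4-bis(TBSO)phenyl]-1-[4-(TBSO)phenyl]prop-2-yn-1-yl]oxy}-4,6-bis(TBSO)phenyl}-2-[4-(TBSO)phenyl]ethan-1-one
Conditions: PPh3, DIAD, toluene, 0 °C to rt
Reagents that add atoms: none
Why: Mitsunobu etherification, in which the acidic phenol displaces the oxyphosphonium of 5 by SN2, so the R carbinol centre is inverted to the S ether centre, which has the geometry required at C2 of the target.

Step 6
Reactants: 8 (S)-aryl propargyl ether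
Product: 9 1-{(2R)-5,7-bis(TBSO)-4-[2,4-bis(TBSO)phenyl]-2-[4-(TBSO)phenyl]-2H-chromen-8-yl}-2-[4-(TBSO)phenyl]ethan-1-one
Conditions: Ph3PAuNTf2 (5 mol%), CH2Cl2, 0 °C to rt, dark; used directly
Reagents that add atoms: none
Why: Monovalent-gold activation of the diaryl alkyne should trigger 6-endo-dig Friedel–Crafts attack by the only free ortho carbon of the trioxygenated ring on the alkyne carbon that bears the electron-rich aryl group (intramolecular hydroarylation of an aryl propargyl ether), without touching the C–O stereocentre.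

Step 7
Reactants: 9 (2R)-2,4-diaryl-2H-chromene
Product: 11 1-{(2R,3R)-3-[2,4-bis(TBSO)benzoyl]-4,6-bis(TBSO)-2-[4-(TBSO)phenyl]-2,3-dihydro-1-benzofuran-7-yl}-2-[4-(TBSO)phenyl]ethan-1-one, via trans-iodanyl hydroxychroman adduct 10 (not isolated)
Conditions: PhI(OH)OTs (1.1 equiv), MeCN–H2O 10:1, −10 to 0 °C, dark; aq. NaHCO3 quench
Reagents that add atoms: water, O
Why: The trivalent-iodine electrophile should add to C3 of the electron-rich C3=C4 bond of 9 on the face opposite the C2 aryl group, water should capture the doubly benzylic C4 cation anti to iodine to give 10, and in the conformer with the C3–I bond equatorial the ring A carbon C4a, antiperiplanar to that bond, should shift from C4 to C3 with loss of PhI while the C4–OH becomes the aryl ketone (semipinacol-type oxidative 1,2-aryl shift). The closest known reactions are the hypervalent-iodine and Tl(NO3)3 ring contractions of flavanones, which run through their 4-alkoxy-2H-chromene enol ethers to trans-2-aryl-2,3-dihydrobenzofuran-3-carboxylates, and of 4-substituted 1,2-dihydronaphthalenes to 1-acylindanes. The dihydrofuran ring closes by a 1,2-shift of an arene carbon through a spiro phenonium ion (3-exo-tet attack of C4a on C3, then cleavage of C4–C4a), a ring contraction that expels the pyran C4 as the exocyclic carbonyl. C2 is untouched and keeps its R configuration, and C3 is set by inversion at the carbon that carried iodine, which places the aroyl group trans to the C2 aryl group (2R,3R), the same isomer that equilibration of the enolizable C3 would favour. The step needs C4a to migrate in preference to the C4 aryl group, the C2 aryl group or loss of the C2 hydrogen: C4a is ortho to O1 and the C5 oxygen and para to the C7 oxygen, it is the only carbon antiperiplanar to an equatorial C3–I bond, and the C4 aryl group, cis to iodine after anti addition, cannot reach that alignment. Chemoselectivity for the chromene double bond over the arenes and the enolizable deoxybenzoin should rest on its 1,1-diaryl, enol-ether-like nucleophilicity at low temperature.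

Step 8
Reactants: 11 (2R,3R)-dihydrobenzofuran deoxybenzoin
Product: 13 1-{(2R,3R)-3-[2,4-bis(TBSO)benzoyl]-4,6-bis(TBSO)-2-[4-(TBSO)phenyl]-2,3-dihydro-1-benzofuran-7-yl}-2-[4-(TBSO)phenyl]prop-2-en-1-one, via Mannich base 12 (not isolated)
Conditions: (CH2O)n (3 equiv), i-Pr2NH2+ CF3CO2− (1 equiv), CF3CO2H (10 mol%), THF, 65 °C
Reagents that add atoms: paraformaldehyde (as formaldehyde), C=O
Why: Mannich methylenation, in which the methyleneiminium ion from paraformaldehyde should attack the enol of the accessible deoxybenzoin CH2 and the Mannich base 12 should lose diisopropylamine to give the 1,1-disubstituted enone, while the hindered tertiary C3–H does not react and any epimerization there returns the trans isomer.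

Step 9
Reactants: 13 hexa-TBS enone
Product: 14 1-[(2R,3R)-3-(2,4-dihydroxybenzoyl)-4,6-dihydroxy-2-(4-hydroxyphenyl)-2,3-dihydro-1-benzofuran-7-yl]-2-(4-hydroxyphenyl)prop-2-en-1-one
Conditions: HF·pyridine (excess), pyridine, THF, 0 °C to rt; pH 7 buffer work-up
Reagents that add atoms: none
Why: Buffered fluoride should cleave the six aryl silyl ethers under weakly acidic conditions that avoid phenoxides, so neither oxa-Michael closure of the free ortho hydroxyl onto the enone nor E1cB opening of the dihydrofuran is promoted and both stereocentres are kept.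

**Compound list**

1 | 2,4-dihydroxybenzaldehyde | O=Cc1ccc(O)cc1O | starting material
2 | 2,4-bis(TBSO)benzaldehyde | O=Cc1ccc(O[Si](C)(C)C(C)(C)C)cc1O[Si](C)(C)C(C)(C)C | intermediate
3 | 1-ethynyl-2,4-bis(TBSO)benzene | C#Cc1ccc(O[Si](C)(C)C(C)(C)C)cc1O[Si](C)(C)C(C)(C)C | intermediate
4 | 4-(TBSO)benzaldehyde | O=Cc1ccc(O[Si](C)(C)C(C)(C)C)cc1 | starting material
5 | (1R)-3-[2,4-bis(TBSO)phenyl]-1-[4-(TBSO)phenyl]prop-2-yn-1-ol | O[C@H](c1ccc(O[Si](C)(C)C(C)(C)C)cc1)C#Cc1ccc(O[Si](C)(C)C(C)(C)C)cc1O[Si](C)(C)C(C)(C)C | intermediate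
6 | 2-(4-hydroxyphenyl)-1-(2,4,6-trihydroxyphenyl)ethan-1-one | O=C(Cc1ccc(O)cc1)c1c(O)cc(O)cc1O | starting material
7 | 1-[2-hydroxy-4,6-bis(TBSO)phenyl]-2-[4-(TBSO)phenyl]ethan-1-one | O=C(Cc1ccc(O[Si](C)(C)C(C)(C)C)cc1)c1c(O)cc(O[Si](C)(C)C(C)(C)C)cc1O[Si](C)(C)C(C)(C)C | intermediate
8 | 1-{2-{[(1S)-3-[2,4-bis(TBSO)phenyl]-1-[4-(TBSO)phenyl]prop-2-yn-1-yl]oxy}-4,6-bis(TBSO)phenyl}-2-[4-(TBSO)phenyl]ethan-1-one | O=C(Cc1ccc(O[Si](C)(C)C(C)(C)C)cc1)c1c(O[C@@H](c2ccc(O[Si](C)(C)C(C)(C)C)cc2)C#Cc2ccc(O[Si](C)(C)C(C)(C)C)cc2O[Si](C)(C)C(C)(C)C)cc(O[Si](C)(C)C(C)(C)C)cc1O[Si](C)(C)C(C)(C)C | intermediate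
9 | 1-{(2R)-5,7-bis(TBSO)-4-[2,4-bis(TBSO)phenyl]-2-[4-(TBSO)phenyl]-2H-chromen-8-yl}-2-[4-(TBSO)phenyl]ethan-1-one | O=C(Cc1ccc(O[Si](C)(C)C(C)(C)C)cc1)c1c(O[Si](C)(C)C(C)(C)C)cc(O[Si](C)(C)C(C)(C)C)c2c1O[C@@H](c1ccc(O[Si](C)(C)C(C)(C)C)cc1)C=C2c1ccc(O[Si](C)(C)C(C)(C)C)cc1O[Si](C)(C)C(C)(C)C | intermediate
10 | 1-{(2S,3S,4S)-5,7-bis(TBSO)-4-[2,4-bis(TBSO)phenyl]-4-hydroxy-3-[phenyl(tosyloxy)iodanyl]-2-[4-(TBSO)phenyl]chroman-8-yl}-2-[4-(TBSO)phenyl]ethan-1-one (2-aryl and iodanyl trans; iodanyl and hydroxyl trans) | O=C(Cc1ccc(O[Si](C)(C)C(C)(C)C)cc1)c1c(O[Si](C)(C)C(C)(C)C)cc(O[Si](C)(C)C(C)(C)C)c2c1O[C@@H](c1ccc(O[Si](C)(C)C(C)(C)C)cc1)[C@H](I(c1ccccc1)OS(=O)(=O)c1ccc(C)cc1)[C@]2(O)c1ccc(O[Si](C)(C)C(C)(C)C)cc1O[Si](C)(C)C(C)(C)C | intermediate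
11 | 1-{(2R,3R)-3-[2,4-bis(TBSO)benzoyl]-4,6-bis(TBSO)-2-[4-(TBSO)phenyl]-2,3-dihydro-1-benzofuran-7-yl}-2-[4-(TBSO)phenyl]ethan-1-one | O=C(Cc1ccc(O[Si](C)(C)C(C)(C)C)cc1)c1c(O[Si](C)(C)C(C)(C)C)cc(O[Si](C)(C)C(C)(C)C)c2c1O[C@@H](c1ccc(O[Si](C)(C)C(C)(C)C)cc1)[C@@H]2C(=O)c1ccc(O[Si](C)(C)C(C)(C)C)cc1O[Si](C)(C)C(C)(C)C | intermediate
12 | 3-(diisopropylamino)-1-{(2R,3R)-3-[2,4-bis(TBSO)benzoyl]-4,6-bis(TBSO)-2-[4-(TBSO)phenyl]-2,3-dihydro-1-benzofuran-7-yl}-2-[4-(TBSO)phenyl]propan-1-one (both epimers at the chain carbon) | O=C(C(CN(C(C)C)C(C)C)c1ccc(O[Si](C)(C)C(C)(C)C)cc1)c1c(O[Si](C)(C)C(C)(C)C)cc(O[Si](C)(C)C(C)(C)C)c2c1O[C@@H](c1ccc(O[Si](C)(C)C(C)(C)C)cc1)[C@@H]2C(=O)c1ccc(O[Si](C)(C)C(C)(C)C)cc1O[Si](C)(C)C(C)(C)C | intermediate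
13 | 1-{(2R,3R)-3-[2,4-bis(TBSO)benzoyl]-4,6-bis(TBSO)-2-[4-(TBSO)phenyl]-2,3-dihydro-1-benzofuran-7-yl}-2-[4-(TBSO)phenyl]prop-2-en-1-one | C=C(C(=O)c1c(O[Si](C)(C)C(C)(C)C)cc(O[Si](C)(C)C(C)(C)C)c2c1O[C@@H](c1ccc(O[Si](C)(C)C(C)(C)C)cc1)[C@@H]2C(=O)c1ccc(O[Si](C)(C)C(C)(C)C)cc1O[Si](C)(C)C(C)(C)C)c1ccc(O[Si](C)(C)C(C)(C)C)cc1 | intermediate
14 | 1-[(2R,3R)-3-(2,4-dihydroxybenzoyl)-4,6-dihydroxy-2-(4-hydroxyphenyl)-2,3-dihydro-1-benzofuran-7-yl]-2-(4-hydroxyphenyl)prop-2-en-1-one | C=C(C(=O)c1c(O)cc(O)c2c1O[C@@H](c1ccc(O)cc1)[C@@H]2C(=O)c1ccc(O)cc1O)c1ccc(O)cc1 | target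

**Step count**

Total steps: 9. Longest linear sequence: 8 steps (steps 1, 2, 3, 5, 6, 7, 8, 9, from 2,4-dihydroxybenzaldehyde); step 4 is a one-step branch.

**Steps most likely to fail**

Step 7. The iodane may leave by other paths: shift of the C4 or C2 aryl group, loss of the C2 hydrogen with aromatization of the pyran ring, or attack of the oxidant on the electron-rich arenes. The sulfonic acid set free may also strip silyl groups or ionize the C2–O bond. The fallback separates addition from migration and sets out from 9. NBS in aqueous THF at 0 °C should give, by the same anti addition, the trans-bromohydrin 1-{(2S,3S,4S)-3-bromo-5,7-bis(TBSO)-4-[2,4-bis(TBSO)phenyl]-4-hydroxy-2-[4-(TBSO)phenyl]chroman-8-yl}-2-[4-(TBSO)phenyl]ethan-1-one F1, which is isolated. Treatment with Ag2CO3 in CH2Cl2 at rt in the dark should then induce silver-assisted loss of bromide with the same C4a shift (halohydrin semipinacol ring contraction), and the route is rejoined at 11.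

Step 5. The oxyphosphonium of the p-silyloxyphenyl propargylic alcohol may ionize, with erosion of enantiopurity and SN2' leakage, and the hindered chelated phenol may attack slowly. The fallback forms the C–O bond under catalyst control and sets out from 4 and 7. Ethynylmagnesium bromide (THF, 0 °C) should add to 4 to give racemic 1-[4-(TBSO)phenyl]prop-2-yn-1-ol F2, and Ac2O/pyridine/DMAP should give the acetate 1-[4-(TBSO)phenyl]prop-2-yn-1-yl acetate F3. Copper-catalysed enantioselective propargylic etherification of F3 with phenol 7 (CuOTf·0.5C6H6, chiral Ph-pybox of the sense that gives R, i-Pr2NEt), which runs through a copper allenylidene, should give the terminal ether 1-{2-{[(1R)-1-[4-(TBSO)phenyl]prop-2-yn-1-yl]oxy}-4,6-bis(TBSO)phenyl}-2-[4-(TBSO)phenyl]ethan-1-one F4. Commercial 4-iodoresorcinol is silylated (TBSCl, imidazole, DMF) to 1-iodo-2,4-bis(TBSO)benzene F5. Copper-free Sonogashira coupling of F4 with F5 (Pd(PPh3)4, piperidine, THF, 50 °C) rejoins the route at 8.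

Step 6. The cationic catalyst may ionize the doubly activated propargylic C–O bond (loss of enantiopurity or C-alkylation), the ortho silyloxy oxygen may attack the activated alkyne, and closure next to the bulky silyl ether may be slow. The fallback sets out from 8 and uses a stoichiometric electrophile under bicarbonate buffer. I2 and NaHCO3 in MeCN at rt should effect 6-endo-dig iodocyclization to 1-{(2S)-5,7-bis(TBSO)-4-[2,4-bis(TBSO)phenyl]-3-iodo-2-[4-(TBSO)phenyl]-2H-chromen-8-yl}-2-[4-(TBSO)phenyl]ethan-1-one F6. Radical deiodination with (Me3Si)3SiH and catalytic Et3B/air in toluene at rt (no palladium, so the allylic C2–O bond is not ionized) rejoins the route at 9.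

**Further compounds**

F1 | step 7 | 1-{(2S,3S,4S)-3-bromo-5,7-bis(TBSO)-4-[2,4-bis(TBSO)phenyl]-4-hydroxy-2-[4-(TBSO)phenyl]chroman-8-yl}-2-[4-(TBSO)phenyl]ethan-1-one | O=C(Cc1ccc(O[Si](C)(C)C(C)(C)C)cc1)c1c(O[Si](C)(C)C(C)(C)C)cc(O[Si](C)(C)C(C)(C)C)c2c1O[C@@H](c1ccc(O[Si](C)(C)C(C)(C)C)cc1)[C@H](Br)[C@]2(O)c1ccc(O[Si](C)(C)C(C)(C)C)cc1O[Si](C)(C)C(C)(C)C
F2 | step 5 | racemic 1-[4-(TBSO)phenyl]prop-2-yn-1-ol | C#CC(O)c1ccc(O[Si](C)(C)C(C)(C)C)cc1
F3 | step 5 | racemic 1-[4-(TBSO)phenyl]prop-2-yn-1-yl acetate | C#CC(OC(C)=O)c1ccc(O[Si](C)(C)C(C)(C)C)cc1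
F4 | step 5 | 1-{2-{[(1R)-1-[4-(TBSO)phenyl]prop-2-yn-1-yl]oxy}-4,6-bis(TBSO)phenyl}-2-[4-(TBSO)phenyl]ethan-1-one | O=C(Cc1ccc(O[Si](C)(C)C(C)(C)C)cc1)c1c(O[C@@H](c2ccc(O[Si](C)(C)C(C)(C)C)cc2)C#C)cc(O[Si](C)(C)C(C)(C)C)cc1O[Si](C)(C)C(C)(C)C
F5 | step 5 | 1-iodo-2,4-bis(TBSO)benzene | Ic1ccc(O[Si](C)(C)C(C)(C)C)cc1O[Si](C)(C)C(C)(C)C
F6 | step 6 | 1-{(2S)-5,7-bis(TBSO)-4-[2,4-bis(TBSO)phenyl]-3-iodo-2-[4-(TBSO)phenyl]-2H-chromen-8-yl}-2-[4-(TBSO)phenyl]ethan-1-one | O=C(Cc1ccc(O[Si](C)(C)C(C)(C)C)cc1)c1c(O[Si](C)(C)C(C)(C)C)cc(O[Si](C)(C)C(C)(C)C)c2c1O[C@@H](c1ccc(O[Si](C)(C)C(C)(C)C)cc1)C(I)=C2c1ccc(O[Si](C)(C)C(C)(C)C)cc1O[Si](C)(C)C(C)(C)C
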